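**Plan**
- Cuts: first the O2′–acyl bond of the isovalerate. Then the pyranone ring at O1–C2 and C3=C4, back to a salicylaldehyde. Then the benzene ring at C8a–C8, C7–C6 and C8a–C4a, back to a methoxyalkyne and a vinylketene. Last, the C1′–C8 carbinol–alkyne bond.
- Enabling feature: carbocyclic ring A of the coumarin (C4a, C5, C6, C7, C8, C8a) is a contiguously tetrasubstituted resorcinol monoether. It has oxygen on C8a, the side chain on C8, methoxy on C7 and carbon C4 on C4a, while C5 and C6 carry hydrogen. A vinylketene (C8a, C6, C5, C4a) and an alkoxyalkyne (C8, C7) deliver exactly this pattern.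
- Forward: the side-chain ynol ether (eight steps) and the diazo enone (two steps) are made separately and joined in the benzannulation, which builds ring A. Pyranone ring B follows by ylide annulation of the salicylaldehyde. PMB-to-isovalerate exchange and desilylation finish the route.
- C4 travels as a dimethyl acetal. Such an enone accepts detrifluoroacetylative diazo transfer and, unlike an ester-conjugated enone, is not a strong dipolarophile for diazo groups. The annulation product is then one hydrolysis away from the aldehyde.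
- Stereochemistry: C2′ (S) is the stereocentre of methyl (R)-glycerate acetonide and is kept throughout. C1′ (R) is set by Felkin–Anh (anti) addition of lithium methoxyacetylide to the α-PMB-oxy aldehyde. No later step breaks either C–O bond.

Key step: step 11

Remark: coumarin numbering (O1 to C8a) and primed side-chain atoms (C1′ benzylic, C2′ allylic) are also used for precursors; PMB = 4-methoxybenzyl, TBS = tert-butyldimethylsilyl; stereocentres that form only to vanish again (benzylidene acetal carbon, ring carbons of annulation intermediates) are left undefined in the SMILES.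

**Step 1**
Reactants: 1 methyl (4R)-2,2-dimethyl-1,3-dioxolane-4-carboxylate
Product: 2 2-[(4R)-2,2-dimethyl-1,3-dioxolan-4-yl]propan-2-ol
Conditions: MeMgBr (2.5 equiv), Et2O, 0 → 25 °C; aq. NH4Cl
Reagents that add atoms: methylmagnesium bromide, C[Mg]Br
Why: Double Grignard addition to the ester gives the tertiary carbinol, and the dioxolane stereocentre (future C2′) is kept because addition to the ester and to the transient methyl ketone outruns enolisation.

**Step 2**
Reactants: 2 2-[(4R)-2,2-dimethyl-1,3-dioxolan-4-yl]propan-2-ol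
Product: 3 (4S)-2,2-dimethyl-4-(prop-1-en-2-yl)-1,3-dioxolane
Conditions: SOCl2, pyridine, 0 °C
Reagents that add atoms: none
Why: Tertiary alcohol dehydration through the chlorosulfite (E2 with pyridine) should take one of the six unhindered methyl hydrogens rather than the single ring C–H next to oxygen, as in the known dehydration of hydroxyisopropyl-dihydrofurans to isopropenyl-dihydrofurans, and the stereocentre is not involved (the descriptor changes only through CIP priorities).

**Step 3**
Reactants: 3 (4S)-2,2-dimethyl-4-(prop-1-en-2-yl)-1,3-dioxolane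
Product: 4 (2S)-3-methylbut-3-ene-1,2-diol
Conditions: AcOH–H2O (4:1), 40 °C; evaporation with toluene
Reagents that add atoms: none
Why: Acid-catalysed hydrolysis of a terminal acetonide is routine, and acetic acid is too weak to ionise the secondary allylic C–O bond.

**Step 4**
Reactants: 4 (2S)-3-methylbut-3-ene-1,2-diol
Product: 5 (4S)-2-(4-methoxyphenyl)-4-(prop-1-en-2-yl)-1,3-dioxolane
Conditions: 4-MeOC6H4CH(OMe)2, pyridinium 4-toluenesulfonate (cat.), CH2Cl2, 25 °C
Reagents that add atoms: 4-methoxybenzaldehyde dimethyl acetal, COc1ccc(C(OC)OC)cc1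
Why: Acid-catalysed transacetalisation closes the 4-methoxybenzylidene acetal, and the new acetal carbon forms as an epimer mixture that does not matter because it becomes a CH2 group in step 5.

**Step 5**
Reactants: 5 (4S)-2-(4-methoxyphenyl)-4-(prop-1-en-2-yl)-1,3-dioxolane
Product: 6 (2S)-2-[(4-methoxybenzyl)oxy]-3-methylbut-3-en-1-ol
Conditions: iBu2AlH (2.5 equiv), CH2Cl2, −78 → 0 °C; aq. potassium sodium tartrate
Reagents that add atoms: none
Why: In this regioselective reductive opening of a 4-methoxybenzylidene acetal, iBu2AlH binds the less hindered primary oxygen, that C–O bond breaks and hydride goes to the oxocarbenium ion, so the PMB group stays on the secondary oxygen.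

**Step 6**
Reactants: 6 (2S)-2-[(4-methoxybenzyl)oxy]-3-methylbut-3-en-1-ol
Product: 7 (2S)-2-[(4-methoxybenzyl)oxy]-3-methylbut-3-enal
Conditions: PhI(OAc)2, 2,2,6,6-tetramethylpiperidin-1-oxyl (cat.), CH2Cl2, 25 °C; NaHCO3 wash, used at once
Reagents that add atoms: none
Why: Oxoammonium-mediated alcohol oxidation stops at the aldehyde and needs no base, which suits an α-alkoxy-β,γ-unsaturated aldehyde that is prone to epimerisation and to migration of the double bond into conjugation.

**Step 7**
Reactants: 8 2-chloro-1,1-dimethoxyethane (chloroacetaldehyde dimethyl acetal); 7 (2S)-2-[(4-methoxybenzyl)oxy]-3-methylbut-3-enal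
Product: 10 (3R,4S)-1-methoxy-4-[(4-methoxybenzyl)oxy]-5-methylhex-5-en-1-yn-3-ol, via lithium methoxyacetylide 9 (not isolated)
Conditions: 8 (1.5 equiv), Et2NH/n-BuLi (4.4 equiv, gives LiNEt2), THF, 0 °C; DMPU, then 7, −78 °C; aq. NaH2PO4/Na2HPO4 (pH 7); Et3N-deactivated silica
Reagents that add atoms: none
Why: Twofold elimination and deprotonation of the chloroacetal give the acetylide, whose 1,2-addition under non-chelating conditions (Li+ in THF/DMPU) follows the polar Felkin–Anh model, with attack anti to the C–OPMB bond and past the α-hydrogen, so the anti (3R,4S) alcohol should be the major isomer and the syn epimer is removed by chromatography.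

**Step 8**
Reactants: 10 (3R,4S)-1-methoxy-4-[(4-methoxybenzyl)oxy]-5-methylhex-5-en-1-yn-3-ol
Product: 11 tert-butyl({(3R,4S)-1-methoxy-4-[(4-methoxybenzyl)oxy]-5-methylhex-5-en-1-yn-3-yl}oxy)dimethylsilane
Conditions: TBSCl, imidazole, DMF, 25 °C
Reagents that add atoms: tert-butyldimethylsilyl chloride, CC(C)(C)[Si](C)(C)Cl
Why: Imidazole-mediated O-silylation runs under weakly basic conditions that the acid-labile ynol ether tolerates, and the silyl ether blocks Meyer–Schuster rearrangement of the alkoxypropargylic alcohol.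

**Step 9**
Reactants: 12 2,2-dimethoxyacetaldehyde (60% aqueous solution); 13 1-(triphenylphosphoranylidene)propan-2-one
Product: 14 (3E)-5,5-dimethoxypent-3-en-2-one
Conditions: CH2Cl2, 25 °C
Reagents that add atoms: none
Why: Wittig olefination with a ketone-stabilised ylide is E-selective and tolerates the water in which the aldehyde is supplied.

**Step 10**
Reactants: 14 (3E)-5,5-dimethoxypent-3-en-2-one
Product: 16 (3E)-1-diazo-5,5-dimethoxypent-3-en-2-one, via trifluoroacetyl diketone 15 (not isolated)
Conditions: LiN(SiMe3)2, THF, −78 °C; CF3CO2CH2CF3, −78 °C; brief cold 5% HCl wash; then 4-acetamidobenzenesulfonyl azide, Et3N, H2O (1 equiv), MeCN, 25 °C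
Reagents that add atoms: 4-acetamidobenzenesulfonyl azide, CC(=O)Nc1ccc(S(=O)(=O)N=[N+]=[N-])cc1 (the two nitrogen atoms of 16); 2,2,2-trifluoroethyl trifluoroacetate, O=C(OCC(F)(F)F)C(F)(F)F (the CF3CO group of 15 only, lost again)
Why: Detrifluoroacetylative diazo transfer (kinetic enolisation at the methyl group, C-trifluoroacetylation, diazo transfer with loss of the activating group) is the established entry to α′-diazo enones because it avoids diazomethane and its dipolar cycloaddition to the enone, and the enone-conjugated acetal is deactivated toward the brief acid wash.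

**Step 11**
Reactants: 11 tert-butyl({(3R,4S)-1-methoxy-4-[(4-methoxybenzyl)oxy]-5-methylhex-5-en-1-yn-3-yl}oxy)dimethylsilane; 16 (3E)-1-diazo-5,5-dimethoxypent-3-en-2-one
Product: 21 6-(dimethoxymethyl)-3-methoxy-2-{(1R,2S)-1-[(tert-butyldimethylsilyl)oxy]-2-[(4-methoxybenzyl)oxy]-3-methylbut-3-en-1-yl}phenol, via vinylketene 17 (not isolated), via alkenylcyclobutenone 18 (not isolated), via dienylketene 19 (not isolated), via cyclohexadienone 20 (not isolated)
Conditions: 11 (1.0 equiv), 16 (1.5 equiv, in portions), degassed CH2Cl2, hν (300 nm lamps, Pyrex), 25 °C; then toluene, 110 °C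
Reagents that add atoms: none
Why: Light expels N2 from 16 and the alkenyl group migrates (photochemical Wolff rearrangement) to give vinylketene 17, which ynol ether 11 traps by [2+2] cycloaddition (C8a–C8 and C6–C7) as 4-alkenylcyclobutenone 18. On heating, 18 undergoes reversible 4π electrocyclic opening to dienylketene 19, whose isomer with the alkenyl group turned inward closes ring A, the only ring formed, by thermal disrotatory 6π electrocyclisation (C8a–C4a) to cyclohexadienone 20, and tautomerisation gives phenol 21. This is the Danheiser benzannulation in its diazo ketone variant, a reaction type established for alkoxy- and siloxyalkynes. No lasting stereocentre is created, since C4 of 18 and C6 of 20 vanish on aromatisation, and C1′ and C2′ are spectators under the neutral conditions. The step needs regioselectivity, and the polarisation of the ynol ether secures it: the carbon β to methoxy (C8) is the nucleophilic one and bonds to the electrophilic ketene carbonyl carbon (C8a), which places the side chain ortho and the methoxy group meta to the new hydroxyl. Chemoselectivity over the isopropenyl group follows from the far higher ketenophilicity of the ynol ether, the Pyrex filter keeps light away from the PMB chromophore, a methyl ynol ether cannot fragment by retro-ene reaction at 110 °C, and generating the ketene at 25 °C before the thermal stage keeps the phenol from intercepting 17.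

**Step 12**
Reactants: 21 6-(dimethoxymethyl)-3-methoxy-2-{(1R,2S)-1-[(tert-butyldimethylsilyl)oxy]-2-[(4-methoxybenzyl)oxy]-3-methylbut-3-en-1-yl}phenol
Product: 22 2-hydroxy-4-methoxy-3-{(1R,2S)-1-[(tert-butyldimethylsilyl)oxy]-2-[(4-methoxybenzyl)oxy]-3-methylbut-3-en-1-yl}benzaldehyde
Conditions: pyridinium 4-toluenesulfonate (cat.), acetone–H2O (10:1), 25 °C
Reagents that add atoms: water, O
Why: In this acetal hydrolysis the ortho-hydroxyl and para-methoxy groups assist ionisation of the benzylic acetal, so a catalytic weak acid suffices and the TBS and PMB ethers are left alone.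

**Step 13**
Reactants: 22 2-hydroxy-4-methoxy-3-{(1R,2S)-1-[(tert-butyldimethylsilyl)oxy]-2-[(4-methoxybenzyl)oxy]-3-methylbut-3-en-1-yl}benzaldehyde
Product: 24 8-{(1R,2S)-1-[(tert-butyldimethylsilyl)oxy]-2-[(4-methoxybenzyl)oxy]-3-methylbut-3-en-1-yl}-7-methoxy-2H-chromen-2-one, via phosphoranylidene acetate 23 (not isolated)
Conditions: Ph3P=C=C=O (1.3 equiv), toluene, 80 → 110 °C
Reagents that add atoms: (triphenylphosphoranylidene)ketene, O=C=C=P(c1ccccc1)(c1ccccc1)c1ccccc1
Why: The phenol O–H adds across the cumulated ylide to give aryl ester ylide 23, whose intramolecular Wittig reaction with the ortho aldehyde closes ring B with the cis C3=C4 geometry enforced by the ring, a known route from salicylaldehydes to coumarins in which the small sp-carbon electrophile suits the hindered phenol.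

**Step 14**
Reactants: 24 8-{(1R,2S)-1-[(tert-butyldimethylsilyl)oxy]-2-[(4-methoxybenzyl)oxy]-3-methylbut-3-en-1-yl}-7-methoxy-2H-chromen-2-one
Product: 25 8-{(1R,2S)-1-[(tert-butyldimethylsilyl)oxy]-2-hydroxy-3-methylbut-3-en-1-yl}-7-methoxy-2H-chromen-2-one
Conditions: DDQ (2,3-dichloro-5,6-dicyano-1,4-benzoquinone), CH2Cl2–aq. NaH2PO4/Na2HPO4 (pH 7, 10:1), 0 °C
Reagents that add atoms: none
Why: Oxidative PMB cleavage (hydride abstraction, then hydrolysis of the oxocarbenium ion) is selective for the electron-rich 4-methoxybenzyl group over the silyl ether, the isopropenyl group and the less electron-rich methoxycoumarin.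

**Step 15**
Reactants: 25 8-{(1R,2S)-1-[(tert-butyldimethylsilyl)oxy]-2-hydroxy-3-methylbut-3-en-1-yl}-7-methoxy-2H-chromen-2-one
Product: 26 (1R,2S)-1-[(tert-butyldimethylsilyl)oxy]-1-(7-methoxy-2-oxo-2H-chromen-8-yl)-3-methylbut-3-en-2-yl 3-methylbutanoate
Conditions: (Me2CHCH2CO)2O, Et3N, 4-(dimethylamino)pyridine (cat.), CH2Cl2, 0 → 25 °C
Reagents that add atoms: 3-methylbutanoic (isovaleric) anhydride, CC(C)CC(=O)OC(=O)CC(C)C
Why: Nucleophile-catalysed acylation of the only free hydroxyl group leaves the C2′–O bond intact, so the configuration is retained.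

**Step 16**
Reactants: 26 (1R,2S)-1-[(tert-butyldimethylsilyl)oxy]-1-(7-methoxy-2-oxo-2H-chromen-8-yl)-3-methylbut-3-en-2-yl 3-methylbutanoate
Product: 27 (1R,2S)-1-hydroxy-1-(7-methoxy-2-oxo-2H-chromen-8-yl)-3-methylbut-3-en-2-yl 3-methylbutanoate (CNP0200399.1)
Conditions: HF·pyridine, pyridine, THF, 0 → 25 °C
Reagents that add atoms: none
Why: Fluoride-driven Si–O cleavage in a buffered, mildly acidic medium never forms the free alkoxide that would trigger acyl migration from O2′ to O1′ or opening of the lactone, and both stereocentres are untouched.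

**Compound list**
1 | methyl (4R)-2,2-dimethyl-1,3-dioxolane-4-carboxylate | COC(=O)[C@H]1COC(C)(C)O1 | starting material
2 | 2-[(4R)-2,2-dimethyl-1,3-dioxolan-4-yl]propan-2-ol | CC(C)(O)[C@H]1COC(C)(C)O1 | intermediate
3 | (4S)-2,2-dimethyl-4-(prop-1-en-2-yl)-1,3-dioxolane | C=C(C)[C@H]1COC(C)(C)O1 | intermediate
4 | (2S)-3-methylbut-3-ene-1,2-diol | C=C(C)[C@H](O)CO | intermediate
5 | (4S)-2-(4-methoxyphenyl)-4-(prop-1-en-2-yl)-1,3-dioxolane (epimers at C2) | C=C(C)[C@H]1COC(c2ccc(OC)cc2)O1 | intermediate
6 | (2S)-2-[(4-methoxybenzyl)oxy]-3-methylbut-3-en-1-ol | C=C(C)[C@H](OCc1ccc(OC)cc1)CO | intermediate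
7 | (2S)-2-[(4-methoxybenzyl)oxy]-3-methylbut-3-enal | C=C(C)[C@H](OCc1ccc(OC)cc1)C=O | intermediate
8 | 2-chloro-1,1-dimethoxyethane | COC(CCl)OC | starting material
9 | lithium methoxyacetylide | [Li]C#COC | intermediate
10 | (3R,4S)-1-methoxy-4-[(4-methoxybenzyl)oxy]-5-methylhex-5-en-1-yn-3-ol | C=C(C)[C@H](OCc1ccc(OC)cc1)[C@H](O)C#COC | intermediate
11 | tert-butyl({(3R,4S)-1-methoxy-4-[(4-methoxybenzyl)oxy]-5-methylhex-5-en-1-yn-3-yl}oxy)dimethylsilane | C=C(C)[C@H](OCc1ccc(OC)cc1)[C@H](O[Si](C)(C)C(C)(C)C)C#COC | intermediate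
12 | 2,2-dimethoxyacetaldehyde | COC(OC)C=O | starting material
13 | 1-(triphenylphosphoranylidene)propan-2-one | CC(=O)C=P(c1ccccc1)(c1ccccc1)c1ccccc1 | starting material
14 | (3E)-5,5-dimethoxypent-3-en-2-one | COC(OC)/C=C/C(C)=O | intermediate
15 | (5E)-1,1,1-trifluoro-7,7-dimethoxyhept-5-ene-2,4-dione | COC(OC)/C=C/C(=O)CC(=O)C(F)(F)F | intermediate
16 | (3E)-1-diazo-5,5-dimethoxypent-3-en-2-one | COC(OC)/C=C/C(=O)C=[N+]=[N-] | intermediate
17 | (3E)-5,5-dimethoxypenta-1,3-dien-1-one | COC(OC)/C=C/C=C=O | intermediate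
18 | 4-[(1E)-3,3-dimethoxyprop-1-en-1-yl]-3-methoxy-2-{(1R,2S)-1-[(tert-butyldimethylsilyl)oxy]-2-[(4-methoxybenzyl)oxy]-3-methylbut-3-en-1-yl}cyclobut-2-en-1-one | C=C(C)[C@H](OCc1ccc(OC)cc1)[C@H](O[Si](C)(C)C(C)(C)C)C1=C(OC)C(/C=C/C(OC)OC)C1=O | intermediate
19 | (3E,5E)-3,7,7-trimethoxy-2-{(1R,2S)-1-[(tert-butyldimethylsilyl)oxy]-2-[(4-methoxybenzyl)oxy]-3-methylbut-3-en-1-yl}hepta-1,3,5-trien-1-one | C=C(C)[C@H](OCc1ccc(OC)cc1)[C@H](O[Si](C)(C)C(C)(C)C)C(=C=O)/C(OC)=C\C=C\C(OC)OC | intermediate
20 | 6-(dimethoxymethyl)-3-methoxy-2-{(1R,2S)-1-[(tert-butyldimethylsilyl)oxy]-2-[(4-methoxybenzyl)oxy]-3-methylbut-3-en-1-yl}cyclohexa-2,4-dien-1-one | C=C(C)[C@H](OCc1ccc(OC)cc1)[C@H](O[Si](C)(C)C(C)(C)C)C1=C(OC)C=CC(C(OC)OC)C1=O | intermediate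
21 | 6-(dimethoxymethyl)-3-methoxy-2-{(1R,2S)-1-[(tert-butyldimethylsilyl)oxy]-2-[(4-methoxybenzyl)oxy]-3-methylbut-3-en-1-yl}phenol | C=C(C)[C@H](OCc1ccc(OC)cc1)[C@H](O[Si](C)(C)C(C)(C)C)c1c(OC)ccc(C(OC)OC)c1O | intermediate
22 | 2-hydroxy-4-methoxy-3-{(1R,2S)-1-[(tert-butyldimethylsilyl)oxy]-2-[(4-methoxybenzyl)oxy]-3-methylbut-3-en-1-yl}benzaldehyde | C=C(C)[C@H](OCc1ccc(OC)cc1)[C@H](O[Si](C)(C)C(C)(C)C)c1c(OC)ccc(C=O)c1O | intermediate
23 | 6-formyl-3-methoxy-2-{(1R,2S)-1-[(tert-butyldimethylsilyl)oxy]-2-[(4-methoxybenzyl)oxy]-3-methylbut-3-en-1-yl}phenyl (triphenylphosphoranylidene)acetate | C=C(C)[C@H](OCc1ccc(OC)cc1)[C@H](O[Si](C)(C)C(C)(C)C)c1c(OC)ccc(C=O)c1OC(=O)C=P(c1ccccc1)(c1ccccc1)c1ccccc1 | intermediate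
24 | 8-{(1R,2S)-1-[(tert-butyldimethylsilyl)oxy]-2-[(4-methoxybenzyl)oxy]-3-methylbut-3-en-1-yl}-7-methoxy-2H-chromen-2-one | C=C(C)[C@H](OCc1ccc(OC)cc1)[C@H](O[Si](C)(C)C(C)(C)C)c1c(OC)ccc2ccc(=O)oc12 | intermediate
25 | 8-{(1R,2S)-1-[(tert-butyldimethylsilyl)oxy]-2-hydroxy-3-methylbut-3-en-1-yl}-7-methoxy-2H-chromen-2-one | C=C(C)[C@H](O)[C@H](O[Si](C)(C)C(C)(C)C)c1c(OC)ccc2ccc(=O)oc12 | intermediate
26 | (1R,2S)-1-[(tert-butyldimethylsilyl)oxy]-1-(7-methoxy-2-oxo-2H-chromen-8-yl)-3-methylbut-3-en-2-yl 3-methylbutanoate | C=C(C)[C@H](OC(=O)CC(C)C)[C@H](O[Si](C)(C)C(C)(C)C)c1c(OC)ccc2ccc(=O)oc12 | intermediate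
27 | (1R,2S)-1-hydroxy-1-(7-methoxy-2-oxo-2H-chromen-8-yl)-3-methylbut-3-en-2-yl 3-methylbutanoate | C=C(C)[C@H](OC(=O)CC(C)C)[C@H](O)c1c(OC)ccc2ccc(=O)oc12 | target

**Step count**
Total steps: 16. Longest linear sequence: 14 (steps 1–8 and 11–16, from 1). The diazo enone branch (steps 9 and 10) is convergent.

**Steps most likely to fail**

**Step 11.**
- What may go wrong: the [2+2] cycloaddition may be slow at an alkyne carbon that carries a branched, doubly oxygenated substituent. Ketene dimerisation, acylation of the newly formed phenol by the ketene, or thermal loss of methanol from the ortho-hydroxy acetal could then take over.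
- Fallback (sets out from 7, comes back at 22): ring A is bought rather than built, and the C8–C1′ bond is made by directed ortho-metalation. Commercial 2-hydroxy-4-methoxybenzaldehyde is protected (MOMCl, iPr2NEt, CH2Cl2) as 4-methoxy-2-(methoxymethoxy)benzaldehyde F1. This is acetalised (HC(OMe)3, MeOH, cat. pyridinium 4-toluenesulfonate) to 1-(dimethoxymethyl)-4-methoxy-2-(methoxymethoxy)benzene F2. n-BuLi in THF at 0 °C removes the proton flanked by the two oxygen substituents and gives [3-(dimethoxymethyl)-6-methoxy-2-(methoxymethoxy)phenyl]lithium F3. This adds to 7 at −78 °C in the Felkin–Anh sense to give (1R,2S)-1-[3-(dimethoxymethyl)-6-methoxy-2-(methoxymethoxy)phenyl]-2-[(4-methoxybenzyl)oxy]-3-methylbut-3-en-1-ol F4. TBSOTf/2,6-lutidine then gives its tert-butyldimethylsilyl ether F5. NaHSO4 on SiO2 in moist CH2Cl2 removes the acetal and the phenolic MOM group and delivers 22.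

**Step 7.**
- What may go wrong: facial selectivity may be poor because lithium partly chelates the PMB oxygen. Base-induced epimerisation, or migration of the double bond of the aldehyde into conjugation, may also occur before addition.
- Fallback (sets out from 10 as obtained, mixed with its C3 epimer, and comes back at 10): stereocontrol is moved from C–C bond formation to hydride delivery, where chelation helps rather than hurts. Activated MnO2 in CH2Cl2 oxidises the epimer mixture to (4S)-1-methoxy-4-[(4-methoxybenzyl)oxy]-5-methylhex-5-en-1-yn-3-one F6. Zn(BH4)2 in Et2O at −78 °C then reduces the zinc chelate of the ketone and PMB oxygens from the face that carries the α-hydrogen. This chelation-controlled reduction, known for α-alkoxy ynones, converges both epimers on the anti alcohol 10.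

**Step 16.**
- What may go wrong: cleavage of the silyl ether may be sluggish, since it is flanked by two ortho substituents and a branched carbon. Under forcing conditions the acyl group may shift from O2′ to O1′, or the benzylic C–O bond may ionise.
- Fallback (sets out from 25, comes back at 27): the silyl group is removed before any ester is present, and the two hydroxyl groups are then told apart by hindrance. Bu4NF in THF at 0 °C converts 25 into 8-[(1R,2S)-1,2-dihydroxy-3-methylbut-3-en-1-yl]-7-methoxy-2H-chromen-2-one F7. One equivalent of 3-methylbutanoyl chloride with 2,4,6-collidine in CH2Cl2 at −78 °C should then acylate the allylic O2′–H in preference to the doubly ortho-flanked benzylic O1′–H, which gives 27 directly.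

**Further compounds**
F1 | step 11 | 4-methoxy-2-(methoxymethoxy)benzaldehyde | COCOc1cc(OC)ccc1C=O
F2 | step 11 | 1-(dimethoxymethyl)-4-methoxy-2-(methoxymethoxy)benzene | COCOc1cc(OC)ccc1C(OC)OC
F3 | step 11 | [3-(dimethoxymethyl)-6-methoxy-2-(methoxymethoxy)phenyl]lithium | [Li]c1c(OC)ccc(C(OC)OC)c1OCOC
F4 | step 11 | (1R,2S)-1-[3-(dimethoxymethyl)-6-methoxy-2-(methoxymethoxy)phenyl]-2-[(4-methoxybenzyl)oxy]-3-methylbut-3-en-1-ol | C=C(C)[C@H](OCc1ccc(OC)cc1)[C@H](O)c1c(OC)ccc(C(OC)OC)c1OCOC
F5 | step 11 | tert-butyl({(1R,2S)-1-[3-(dimethoxymethyl)-6-methoxy-2-(methoxymethoxy)phenyl]-2-[(4-methoxybenzyl)oxy]-3-methylbut-3-en-1-yl}oxy)dimethylsilane | C=C(C)[C@H](OCc1ccc(OC)cc1)[C@H](O[Si](C)(C)C(C)(C)C)c1c(OC)ccc(C(OC)OC)c1OCOC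
F6 | step 7 | (4S)-1-methoxy-4-[(4-methoxybenzyl)oxy]-5-methylhex-5-en-1-yn-3-one | C=C(C)[C@H](OCc1ccc(OC)cc1)C(=O)C#COC
F7 | step 16 | 8-[(1R,2S)-1,2-dihydroxy-3-methylbut-3-en-1-yl]-7-methoxy-2H-chromen-2-one | C=C(C)[C@H](O)[C@H](O)c1c(OC)ccc2ccc(=O)oc12
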